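The route cuts the diaryl ether bond between the ring C oxygen (O at C3 of the catechol ring) and C4 of the para-phenylene ring D. Ring D carries that oxygen para to the benzylic carbon of its bridge to dibenzofuran C1. Raised to a ketone, this carbon turns ring D into a 4-fluorophenyl ketone, so that fluoride-triggered desilylation and SNAr close the 18-membered macrocycle in one operation. The precursor is a 1,3,7-trisubstituted dibenzofuran with a CH2C(=O)C6H4F arm at C1 and a 2-arylethyl arm at C7 ending in a silyl-protected phenol. One final hydrogenolysis erases the carbonyl and both benzyl ethers.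

Key step: step 9

Ring letters: ring A is the phenolic ring of the dibenzofuran, ring B its other benzo ring, ring C the catechol ring, ring D the para-phenylene ring.
Assumption: the target is taken as drawn, without stereocentres; any conformational chirality of the macrocycle is not addressed.

Step 1
Reactants: 1 1-bromo-3,5-dimethoxybenzene
Product: 2 1-bromo-2-iodo-3,5-dimethoxybenzene
Conditions: NIS (1.05 equiv), TFA (cat.), MeCN, 0 °C to rt
Reagents that add atoms: N-iodosuccinimide, O=C1CCC(=O)N1I
Why: Electrophilic aromatic iodination should go to the position next to bromine, which is para to one methoxy group and less crowded than the position between the two methoxy groups.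

Step 2
Reactants: 2 1-bromo-2-iodo-3,5-dimethoxybenzene; 3 (4-chloro-2-fluorophenyl)boronic acid
Product: 4 2-bromo-4'-chloro-2'-fluoro-4,6-dimethoxy-1,1'-biphenyl
Conditions: Pd(PPh3)4 (5 mol%), K2CO3, 1,4-dioxane/H2O, 80 °C
Reagents that add atoms: none
Why: Suzuki–Miyaura coupling, in which oxidative addition into C–I is much faster than into the neighbouring C–Br or the C–Cl of the boronic acid, so only the iodide should be replaced.

Step 3
Reactants: 4 2-bromo-4'-chloro-2'-fluoro-4,6-dimethoxy-1,1'-biphenyl
Product: 5 6-bromo-4'-chloro-2'-fluoro-1,1'-biphenyl-2,4-diol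
Conditions: BBr3 (4 equiv), CH2Cl2, −78 °C to rt; then H2O
Reagents that add atoms: none
Why: Lewis acid cleavage of both aryl methyl ethers with BBr3 should free the resorcinol while the three aryl halides stay untouched.

Step 4
Reactants: 5 6-bromo-4'-chloro-2'-fluoro-1,1'-biphenyl-2,4-diol
Product: 7 3-(benzyloxy)-1-bromo-7-chlorodibenzofuran, via 1-bromo-7-chlorodibenzofuran-3-ol 6 (not isolated)
Conditions: K2CO3 (3 equiv), NMP, 150 °C, argon; then 25 °C, BnBr (1.1 equiv)
Reagents that add atoms: benzyl bromide, BrCc1ccccc1
Why: Intramolecular SNAr closes the furan ring because only the hydroxyl ortho to the biaryl bond can reach the C–F carbon, which tells the two resorcinol oxygens apart by geometry, and the remaining para phenoxide is then benzylated in the same pot (Williamson ether synthesis).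

Step 5
Reactants: 7 3-(benzyloxy)-1-bromo-7-chlorodibenzofuran; 8 1-(4-fluorophenyl)ethanone
Product: 9 2-[3-(benzyloxy)-7-chlorodibenzofuran-1-yl]-1-(4-fluorophenyl)ethanone
Conditions: Pd2(dba)3 (2.5 mol%), Xantphos (6 mol%), K3PO4, toluene, 90 °C
Reagents that add atoms: none
Why: Palladium-catalysed α-arylation of the methyl ketone enolate should take place at the C–Br bond, since this catalyst leaves the C–Cl bond alone and the crowded product resists a second arylation.

Step 6
Reactants: 10 4-(benzyloxy)-3-hydroxybenzaldehyde
Product: 11 4-(benzyloxy)-3-[(triisopropylsilyl)oxy]benzaldehyde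
Conditions: TIPSCl, imidazole, DMF, rt
Reagents that add atoms: triisopropylsilyl chloride, CC(C)[Si](Cl)(C(C)C)C(C)C
Why: Imidazole-promoted silylation of the free phenol should give an aryl silyl ether that withstands the basic steps ahead and is removed later by fluoride.

Step 7
Reactants: 11 4-(benzyloxy)-3-[(triisopropylsilyl)oxy]benzaldehyde
Product: 12 1-(benzyloxy)-4-ethenyl-2-[(triisopropylsilyl)oxy]benzene
Conditions: Ph3PCH3Br, KOtBu, THF, 0 °C to rt
Reagents that add atoms: methyltriphenylphosphonium bromide, C[P+](c1ccccc1)(c1ccccc1)c1ccccc1.[Br-]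
Why: Wittig methylenation of the aldehyde should proceed cleanly, since the silyl and benzyl ethers are inert to the non-stabilised ylide.

Step 8
Reactants: 12 1-(benzyloxy)-4-ethenyl-2-[(triisopropylsilyl)oxy]benzene; 13 9-borabicyclo[3.3.1]nonane (9-BBN); 9 2-[3-(benzyloxy)-7-chlorodibenzofuran-1-yl]-1-(4-fluorophenyl)ethanone
Product: 15 2-[3-(benzyloxy)-7-{2-[4-(benzyloxy)-3-(triisopropylsilyloxy)phenyl]ethyl}dibenzofuran-1-yl]-1-(4-fluorophenyl)ethanone, via B-alkyl-9-BBN adduct 14 (not isolated)
Conditions: 12 (slight excess over 9-BBN), THF, rt; then 9, Pd(OAc)2 (5 mol%), SPhos (10 mol%), K3PO4 (aq), THF, 65 °C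
Reagents that add atoms: none
Why: Anti-Markovnikov hydroboration of the styrene followed by B-alkyl Suzuki–Miyaura coupling at the aryl chloride should build the CH2CH2 bridge without any hydrogenation, so the benzyl ethers, the ketone and the C–F bond survive (no B–H is left to reduce the ketone because the styrene is in excess).

Step 9
Reactants: 15 2-[3-(benzyloxy)-7-{2-[4-(benzyloxy)-3-(triisopropylsilyloxy)phenyl]ethyl}dibenzofuran-1-yl]-1-(4-fluorophenyl)ethanone
Product: 17 macrocyclic aryl ketone (bis-O-benzyl asterelin A bearing C=O at the bridge carbon bonded to ring D), via free phenol 16 (not isolated)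
Conditions: CsF (5 equiv), DMF, 0.002 M (syringe-pump addition of 15), 100 °C, argon
Reagents that add atoms: none
Why: Fluoride strips the triisopropylsilyl group from the ring C oxygen, and the caesium phenoxide adds to C4 of ring D, para to the ketone, to give a Meisenheimer adduct whose charge rests on the carbonyl oxygen; loss of fluoride then gives the diaryl ether. The closest known reaction type is the SNAr etherification of 4-fluorophenyl ketones by phenoxides or silylated phenols, as used for poly(aryl ether ketone)s and for macrocyclic diaryl ethers. The only ring closed is the 18-membered macrocycle, by end-to-end addition–elimination at an sp2 carbon. No stereocentre is formed. The step needs ring closure to beat chain growth and needs a single nucleophile: high dilution with slow addition and the two arms held on the rigid dibenzofuran favour cyclisation, both other oxygens are benzyl ethers, and the weakly basic fluoride should keep enolisation of the CH2 next to the carbonyl low.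

Step 10
Reactants: 17 macrocyclic aryl ketone
Product: 18 asterelin A
Conditions: H2 (4 bar), 10% Pd/C, EtOAc/AcOH, HClO4 (cat.), rt
Reagents that add atoms: none
Why: Catalytic hydrogenolysis should cleave both O-benzyl groups and, under acid, take the aryl ketone through its benzylic alcohol to CH2, helped by the para aryloxy donor now on ring D.

Compound list
1 | 1-bromo-3,5-dimethoxybenzene | COc1cc(Br)cc(OC)c1 | starting material
2 | 1-bromo-2-iodo-3,5-dimethoxybenzene | COc1cc(Br)c(I)c(OC)c1 | intermediate
3 | (4-chloro-2-fluorophenyl)boronic acid | OB(O)c1ccc(Cl)cc1F | starting material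
4 | 2-bromo-4'-chloro-2'-fluoro-4,6-dimethoxy-1,1'-biphenyl | COc1cc(Br)c(-c2ccc(Cl)cc2F)c(OC)c1 | intermediate
5 | 6-bromo-4'-chloro-2'-fluoro-1,1'-biphenyl-2,4-diol | Oc1cc(Br)c(-c2ccc(Cl)cc2F)c(O)c1 | intermediate
6 | 1-bromo-7-chlorodibenzofuran-3-ol (formed in the flask) | Oc1cc(Br)c2c(c1)oc1cc(Cl)ccc12 | intermediate
7 | 3-(benzyloxy)-1-bromo-7-chlorodibenzofuran | Brc1cc(OCc2ccccc2)cc2oc3cc(Cl)ccc3c12 | intermediate
8 | 1-(4-fluorophenyl)ethanone | CC(=O)c1ccc(F)cc1 | starting material
9 | 2-[3-(benzyloxy)-7-chlorodibenzofuran-1-yl]-1-(4-fluorophenyl)ethanone | O=C(Cc1cc(OCc2ccccc2)cc2oc3cc(Cl)ccc3c12)c1ccc(F)cc1 | intermediate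
10 | 4-(benzyloxy)-3-hydroxybenzaldehyde | O=Cc1ccc(OCc2ccccc2)c(O)c1 | starting material
11 | 4-(benzyloxy)-3-[(triisopropylsilyl)oxy]benzaldehyde | O=Cc1ccc(OCc2ccccc2)c(O[Si](C(C)C)(C(C)C)C(C)C)c1 | intermediate
12 | 1-(benzyloxy)-4-ethenyl-2-[(triisopropylsilyl)oxy]benzene | C=Cc1ccc(OCc2ccccc2)c(O[Si](C(C)C)(C(C)C)C(C)C)c1 | intermediate
13 | 9-borabicyclo[3.3.1]nonane (9-BBN, drawn as monomer) | B1C2CCCC1CCC2 | starting material
14 | 9-{2-[4-(benzyloxy)-3-(triisopropylsilyloxy)phenyl]ethyl}-9-borabicyclo[3.3.1]nonane (formed in the flask) | C(Cc1ccc(OCc2ccccc2)c(O[Si](C(C)C)(C(C)C)C(C)C)c1)B1C2CCCC1CCC2 | intermediate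
15 | 2-[3-(benzyloxy)-7-{2-[4-(benzyloxy)-3-(triisopropylsilyloxy)phenyl]ethyl}dibenzofuran-1-yl]-1-(4-fluorophenyl)ethanone | O=C(Cc1cc(OCc2ccccc2)cc2oc3cc(CCc4ccc(OCc5ccccc5)c(O[Si](C(C)C)(C(C)C)C(C)C)c4)ccc3c12)c1ccc(F)cc1 | intermediate
16 | 2-[3-(benzyloxy)-7-{2-[4-(benzyloxy)-3-hydroxyphenyl]ethyl}dibenzofuran-1-yl]-1-(4-fluorophenyl)ethanone (formed in the flask, present as its caesium phenoxide) | O=C(Cc1cc(OCc2ccccc2)cc2oc3cc(CCc4ccc(OCc5ccccc5)c(O)c4)ccc3c12)c1ccc(F)cc1 | intermediate
17 | macrocyclic aryl ketone: asterelin A with both hydroxyls as benzyl ethers and C=O at the bridge carbon bonded to ring D | c1ccccc1COc1cc2c3c(c1)oc1cc(ccc13)CCc1ccc(OCc3ccccc3)c(c1)Oc1ccc(cc1)C(=O)C2 | intermediate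
18 | asterelin A | Oc1cc2c3c(c1)oc1cc(ccc13)CCc1ccc(O)c(c1)Oc1ccc(cc1)CC2 | target

Total step count: 10 steps.
Longest linear sequence: 8 steps (steps 1, 2, 3, 4, 5, 8, 9, 10, from 1 to 18).

Steps most likely to fail

Step 9. Ring closure may lose to intermolecular ether formation and chain growth. The CH2 flanked by the carbonyl and the dibenzofuran may also be deprotonated, which switches off the activation of ring D and opens condensation paths. The fallback sets out from 15 and removes the acidic position while raising the activation. SeO2 in dioxane/H2O at 100 °C should oxidise that CH2 to give the silyl-protected 1,2-diketone F1. CsF in DMF at high dilution should then pass through the free phenol 1,2-diketone F2 and close the same O–C bond at lower temperature to give the macrocyclic 1,2-diketone F3. Hydrogenolysis (H2, 10% Pd/C, AcOH, HClO4) should reduce both benzylic carbonyl groups to CH2 and cleave both benzyl ethers, so the fallback comes back to the route at 18.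

Step 5. Oxidative addition and reductive elimination at the crowded bay position C1 may be slow, the more acidic product may be arylated a second time, or the catalyst may insert into the C–Cl bond. The fallback sets out from 7 and replaces the enolate coupling by an aryl nucleophile and an epoxide. Mg turnings with LiCl in THF should insert into the C–Br bond only and give the arylmagnesium bromide F4. CuI-catalysed opening of purchased 2-(4-fluorophenyl)oxirane (Fc1ccc(cc1)C1CO1) at its terminal carbon should give the racemic alcohol F5. Dess–Martin periodinane should oxidise F5 to the ketone, so the fallback comes back at 9.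

Step 4. Displacement of the unactivated fluoride may be slow at 150 °C, so that the electron-rich resorcinol dianion decomposes or is benzylated before the furan has closed. The fallback sets out from 2 and closes the furan by acid instead of base. Suzuki–Miyaura coupling of 2 with purchased (4-chloro-2-methoxyphenyl)boronic acid (COc1cc(Cl)ccc1B(O)O), under the conditions of step 2, should give the trimethoxybiphenyl F6. BBr3 should give the triol F7. TsOH in refluxing toluene with removal of water should close the ring by dehydration through the keto tautomer of the resorcinol ring, where again only the ortho pair of hydroxyls can react. The fallback comes back at 6, which is benzylated (K2CO3, BnBr, DMF) to 7 as in step 4.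

Further compounds
F1 | step 9 | 1-[3-(benzyloxy)-7-{2-[4-(benzyloxy)-3-(triisopropylsilyloxy)phenyl]ethyl}dibenzofuran-1-yl]-2-(4-fluorophenyl)ethane-1,2-dione | O=C(C(=O)c1cc(OCc2ccccc2)cc2oc3cc(CCc4ccc(OCc5ccccc5)c(O[Si](C(C)C)(C(C)C)C(C)C)c4)ccc3c12)c1ccc(F)cc1
F2 | step 9 | 1-[3-(benzyloxy)-7-{2-[4-(benzyloxy)-3-hydroxyphenyl]ethyl}dibenzofuran-1-yl]-2-(4-fluorophenyl)ethane-1,2-dione (formed in the flask) | O=C(C(=O)c1cc(OCc2ccccc2)cc2oc3cc(CCc4ccc(OCc5ccccc5)c(O)c4)ccc3c12)c1ccc(F)cc1
F3 | step 9 | macrocyclic 1,2-diketone: bis-O-benzyl asterelin A with both carbons of the ring A to ring D bridge as C=O | c1ccccc1COc1cc2c3c(c1)oc1cc(ccc13)CCc1ccc(OCc3ccccc3)c(c1)Oc1ccc(cc1)C(=O)C2=O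
F4 | step 5 | [3-(benzyloxy)-7-chlorodibenzofuran-1-yl]magnesium bromide (formed in the flask) | Br[Mg]c1cc(OCc2ccccc2)cc2oc3cc(Cl)ccc3c12
F5 | step 5 | 2-[3-(benzyloxy)-7-chlorodibenzofuran-1-yl]-1-(4-fluorophenyl)ethanol (racemic) | OC(Cc1cc(OCc2ccccc2)cc2oc3cc(Cl)ccc3c12)c1ccc(F)cc1
F6 | step 4 | 2-bromo-4'-chloro-2',4,6-trimethoxy-1,1'-biphenyl | COc1cc(Br)c(-c2ccc(Cl)cc2OC)c(OC)c1
F7 | step 4 | 6-bromo-4'-chloro-1,1'-biphenyl-2,2',4-triol | Oc1cc(Br)c(-c2ccc(Cl)cc2O)c(O)c1
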